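**Strategy.** The route rests on cutting the C2–C3 bond of the 4-methylidene-5-oxooxolane ring (O1, C2 bearing the acetoxy-methylpropenyl arm, C3 bearing the acyloxy side chain, C4 exocyclic methylidene, C5 carbonyl). This trans-2,3-disubstituted α-methylene lactone is the retron of a carbonyl 2-(alkoxycarbonyl)allylation. A geometrically defined 2-(methoxycarbonyl)allyl pinacol boronate, which already carries the silyl-protected carbinol stereocentre and the hydroxy-methylpentenyl chain, is united with achiral (E)-4-acetoxy-3-methylbut-2-enal. One operation forms C2–C3 through a closed chair transition state, sets both ring stereocentres, shifts the alkene into the exocyclic position and closes the lactone with loss of MeOBpin. Both precursors are acyclic.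

Key step: step 11

Assumption: the (R,R)-bisphosphoramide of step 2 is taken to direct attack to the Re face of the ynal (its antipode is used if the sense is opposite), and oxirane 13 is used as the racemate because its stereocentre is destroyed in step 8.

Step 1
Reactants: 1 ethyl 3-methylbut-2-enoate
Product: 3 tert-butyl[(1-ethoxy-3-methylbuta-1,3-dien-1-yl)oxy]dimethylsilane, via lithium dienolate 2 (not isolated)
Conditions: LiN(i-Pr)2, THF, −78 °C; then TBSCl, DMPU, −78 °C to rt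
Reagents that add atoms: tert-butyldimethylsilyl chloride (TBSCl), CC(C)(C)[Si](C)(C)Cl
Why: Kinetic γ-deprotonation of the β,β-dimethyl enoate gives the extended lithium enolate, which is silylated on oxygen (silyl ketene acetal formation); no stereocentre is formed and the ketene acetal geometry is inconsequential.

Step 2
Reactants: 3 tert-butyl[(1-ethoxy-3-methylbuta-1,3-dien-1-yl)oxy]dimethylsilane; 4 3-(trimethylsilyl)prop-2-ynal
Product: 5 ethyl (2E,5R)-5-hydroxy-3-methyl-7-(trimethylsilyl)hept-2-en-6-ynoate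
Conditions: SiCl4, (R,R)-binaphthyldiamine-derived bisphosphoramide (5 mol%), i-Pr2NEt (10 mol%), CH2Cl2, −78 °C; aq. KF/NaHCO3 work-up
Reagents that add atoms: none
Why: Vinylogous Mukaiyama aldol reaction under Lewis-base-activated SiCl4 catalysis, in which the dienolate attacks through its terminal CH2 on the Re face of the catalyst-bound ynal in an open transition state, which should set C5 as (R) and give the (2E)-enoate.

Step 3
Reactants: 5 ethyl (2E,5R)-5-hydroxy-3-methyl-7-(trimethylsilyl)hept-2-en-6-ynoate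
Product: 6 ethyl (2E,5R)-3-methyl-5-[(triethylsilyl)oxy]-7-(trimethylsilyl)hept-2-en-6-ynoate
Conditions: TESCl, imidazole, CH2Cl2, 0 °C
Reagents that add atoms: triethylsilyl chloride (TESCl), CC[Si](Cl)(CC)CC
Why: Standard silylation of the secondary propargylic alcohol; the triethylsilyl ether can later be removed beside the tert-butyldiphenylsilyl ether and prevents butenolide formation once the cis ester is in place in step 7.

Step 4
Reactants: 6 ethyl (2E,5R)-3-methyl-5-[(triethylsilyl)oxy]-7-(trimethylsilyl)hept-2-en-6-ynoate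
Product: 7 (2E,5R)-3-methyl-5-[(triethylsilyl)oxy]-7-(trimethylsilyl)hept-2-en-6-yn-1-ol
Conditions: i-Bu2AlH (2.2 equiv), CH2Cl2, −78 °C; aq. KNa tartrate
Reagents that add atoms: none
Why: 1,2-Reduction of the enoate by i-Bu2AlH at low temperature should give the allylic alcohol without touching the silyl ethers, the silylalkyne or the alkene geometry.

Step 5
Reactants: 7 (2E,5R)-3-methyl-5-[(triethylsilyl)oxy]-7-(trimethylsilyl)hept-2-en-6-yn-1-ol
Product: 8 tert-butyl({(2E,5R)-3-methyl-5-[(triethylsilyl)oxy]-7-(trimethylsilyl)hept-2-en-6-yn-1-yl}oxy)diphenylsilane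
Conditions: TBDPSCl, imidazole, CH2Cl2, rt
Reagents that add atoms: tert-butyldiphenylsilyl chloride (TBDPSCl), CC(C)(C)[Si](Cl)(c1ccccc1)c1ccccc1
Why: Silylation of the primary allylic alcohol with a robust silyl group that survives the organometallic steps and the later selective removal of the triethylsilyl ether.

Step 6
Reactants: 8 tert-butyl({(2E,5R)-3-methyl-5-[(triethylsilyl)oxy]-7-(trimethylsilyl)hept-2-en-6-yn-1-yl}oxy)diphenylsilane
Product: 10 methyl (4R,6E)-8-[(tert-butyldiphenylsilyl)oxy]-6-methyl-4-[(triethylsilyl)oxy]oct-6-en-2-ynoate, via lithium acetylide 9 (not isolated)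
Conditions: MeLi·LiBr, THF, 0 °C to rt; then ClCO2Me, −78 to 0 °C
Reagents that add atoms: methyl chloroformate, COC(=O)Cl
Why: MeLi attacks the trimethylsilyl group of the alkynylsilane (silicon-to-lithium exchange) and the lithium acetylide is C-acylated by the chloroformate; the ether-protected stereocentre is not involved.

Step 7
Reactants: 10 methyl (4R,6E)-8-[(tert-butyldiphenylsilyl)oxy]-6-methyl-4-[(triethylsilyl)oxy]oct-6-en-2-ynoate
Product: 12 methyl (2Z,4R,6E)-8-[(tert-butyldiphenylsilyl)oxy]-6-methyl-2-[(4,4,5,5-tetramethyl-1,3,2-dioxaborolan-2-yl)methyl]-4-[(triethylsilyl)oxy]octa-2,6-dienoate, via vinylalane 11 (not isolated)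
Conditions: i-Bu2AlH, HMPA, THF, 0 °C; then ICH2Bpin, 0 °C to rt
Reagents that add atoms: 2-(iodomethyl)-4,4,5,5-tetramethyl-1,3,2-dioxaborolane (ICH2Bpin), CC1(C)OB(CI)OC1(C)C
Why: Conjugate hydroalumination of the ynoate by the i-Bu2AlH–HMPA complex places hydride on C3 and aluminium on C2 on the same side, and C-alkylation of this α-alumino enoate by the iodomethylboronate occurs with retention, so C4 should end up cis to the ester and trans to CH2B (hydroalumination–alkylation of alkynoates).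

Step 8
Reactants: 13 2-methyl-2-vinyloxirane
Product: 14 (2E)-4-chloro-2-methylbut-2-en-1-ol
Conditions: TiCl4, CH2Cl2, −85 °C; aqueous work-up
Reagents that add atoms: TiCl4 (titanium tetrachloride), Cl[Ti](Cl)(Cl)Cl
Why: Lewis-acid-mediated SN2′ opening of the vinyl oxirane delivers chloride to the vinyl terminus of the titanium-bound epoxide and should give mainly the (E)-trisubstituted allylic chloride.

Step 9
Reactants: 14 (2E)-4-chloro-2-methylbut-2-en-1-ol
Product: 15 (2E)-4-chloro-2-methylbut-2-en-1-yl acetate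
Conditions: Ac2O, pyridine, DMAP (cat.), CH2Cl2, 0 °C
Reagents that add atoms: acetic anhydride, CC(=O)OC(C)=O
Why: DMAP-catalysed acetylation of the primary allylic alcohol; the allylic chloride is inert to these conditions.

Step 10
Reactants: 15 (2E)-4-chloro-2-methylbut-2-en-1-yl acetate
Product: 16 (2E)-2-methyl-4-oxobut-2-en-1-yl acetate
Conditions: NMO, KI (cat.), 4 Å MS, MeCN, rt to 45 °C
Reagents that add atoms: N-methylmorpholine N-oxide (NMO), C[N+]1([O-])CCOCC1
Why: Amine N-oxide (Kornblum-type) oxidation, in which iodide-catalysed SN2 displacement of the primary allylic chloride by the N-oxide oxygen is followed by elimination of N-methylmorpholine, gives the enal under non-acidic conditions that should leave the acetate and the (E)-geometry intact.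

Step 11
Reactants: 12 methyl (2Z,4R,6E)-8-[(tert-butyldiphenylsilyl)oxy]-6-methyl-2-[(4,4,5,5-tetramethyl-1,3,2-dioxaborolan-2-yl)methyl]-4-[(triethylsilyl)oxy]octa-2,6-dienoate; 16 (2E)-2-methyl-4-oxobut-2-en-1-yl acetate
Product: 18 [(2E)-3-{(2R,3S)-3-[(1R,3E)-5-[(tert-butyldiphenylsilyl)oxy]-3-methyl-1-[(triethylsilyl)oxy]pent-3-en-1-yl]-4-methylidene-5-oxooxolan-2-yl}-2-methylprop-2-en-1-yl] acetate, via O-boryl hydroxy ester 17 (not isolated)
Conditions: Sc(OTf)3 (10 mol%), 4 Å MS, toluene, 0 °C to rt, then 40 °C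
Reagents that add atoms: none
Why: The Sc(OTf)3-activated pinacol boronate adds to the aldehyde carbonyl of 16 through a closed six-membered chair transition state (boron bound to the carbonyl oxygen, SE2′), so that the boronate γ-carbon (future ring C3) bonds to the aldehyde carbon (future ring C2) while the alkene moves into the exocyclic methylidene position; the O-boryl alkoxide 17 then closes the lactone by 5-exo-trig acyl substitution on the methyl ester with loss of MeOBpin, overall a formal (3+2) annulation of the 2-(methoxycarbonyl)allyl unit across C=O. The closest known reaction type is the Lewis-acid-catalysed tandem allylboration–lactonisation of 2-(alkoxycarbonyl)allylboronates with aldehydes. The relative configuration at ring C2/C3 follows from the boronate geometry: the carbinol-bearing substituent is trans to CH2B and therefore equatorial, as is the alkenyl group of 16, which gives the anti adduct and hence the 2,3-trans lactone. The absolute configuration is relayed from the silyloxy stereocentre: A(1,3) strain with the cis ester holds its C–H bond in the alkene plane, the CH2 chain lies anti to the forming bond and the OSiEt3 group outside, so the aldehyde is expected to attack the face that leads to (2R,3S)-18 (the 3S descriptor reflects silicon priority; the geometry is that of the target). The step needs 1,2- rather than 1,4-addition to the enal and retention of the boronate geometry; both are secured by the cyclic boron-to-oxygen delivery and the configurational stability of allyl pinacol boronates.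

Step 12
Reactants: 18 [(2E)-3-{(2R,3S)-3-[(1R,3E)-5-[(tert-butyldiphenylsilyl)oxy]-3-methyl-1-[(triethylsilyl)oxy]pent-3-en-1-yl]-4-methylidene-5-oxooxolan-2-yl}-2-methylprop-2-en-1-yl] acetate
Product: 19 [(2E)-3-{(2R,3R)-3-[(1R,3E)-5-[(tert-butyldiphenylsilyl)oxy]-1-hydroxy-3-methylpent-3-en-1-yl]-4-methylidene-5-oxooxolan-2-yl}-2-methylprop-2-en-1-yl] acetate
Conditions: HF·pyridine, pyridine, THF, 0 °C
Reagents that add atoms: none
Why: Buffered fluoride cleaves the secondary triethylsilyl ether much faster than the primary tert-butyldiphenylsilyl ether and should not disturb the acetate or the lactone; the trans lactone is the more stable ring, so translactonisation onto the freed hydroxyl is not expected.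

Step 13
Reactants: 19 [(2E)-3-{(2R,3R)-3-[(1R,3E)-5-[(tert-butyldiphenylsilyl)oxy]-1-hydroxy-3-methylpent-3-en-1-yl]-4-methylidene-5-oxooxolan-2-yl}-2-methylprop-2-en-1-yl] acetate
Product: 20 (1R,3E)-1-{(2R,3R)-2-[(1E)-3-acetoxy-2-methylprop-1-en-1-yl]-4-methylidene-5-oxooxolan-3-yl}-5-[(tert-butyldiphenylsilyl)oxy]-3-methylpent-3-en-1-yl 2-methylprop-2-enoate
Conditions: methacrylic anhydride, Et3N, DMAP (cat.), CH2Cl2, 0 °C to rt
Reagents that add atoms: methacrylic anhydride, C=C(C)C(=O)OC(=O)C(C)=C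
Why: DMAP-catalysed acylation of the secondary alcohol proceeds with retention at the carbinol carbon, and only one ester can form because the primary hydroxyl is still silylated.

Step 14
Reactants: 20 (1R,3E)-1-{(2R,3R)-2-[(1E)-3-acetoxy-2-methylprop-1-en-1-yl]-4-methylidene-5-oxooxolan-3-yl}-5-[(tert-butyldiphenylsilyl)oxy]-3-methylpent-3-en-1-yl 2-methylprop-2-enoate
Product: 21 (1R,3E)-1-{(2R,3R)-2-[(1E)-3-acetoxy-2-methylprop-1-en-1-yl]-4-methylidene-5-oxooxolan-3-yl}-5-hydroxy-3-methylpent-3-en-1-yl 2-methylprop-2-enoate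
Conditions: HF·pyridine, THF, 0 °C to rt
Reagents that add atoms: none
Why: Fluoride-mediated desilylation under mildly acidic conditions should free the primary allylic alcohol without ester migration, conjugate addition to the methylidene lactone or cleavage of the acetate and methacrylate.

**Compound list**

1 | ethyl 3-methylbut-2-enoate | CCOC(=O)C=C(C)C | starting material
2 | lithium 1-ethoxy-3-methylbuta-1,3-dien-1-olate (lithium dienolate) | [Li]OC(OCC)=CC(C)=C | intermediate
3 | tert-butyl[(1-ethoxy-3-methylbuta-1,3-dien-1-yl)oxy]dimethylsilane | C=C(C)C=C(OCC)O[Si](C)(C)C(C)(C)C | intermediate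
4 | 3-(trimethylsilyl)prop-2-ynal | C[Si](C)(C)C#CC=O | starting material
5 | ethyl (2E,5R)-5-hydroxy-3-methyl-7-(trimethylsilyl)hept-2-en-6-ynoate | C[Si](C)(C)C#C[C@H](O)C/C(C)=C/C(=O)OCC | intermediate
6 | ethyl (2E,5R)-3-methyl-5-[(triethylsilyl)oxy]-7-(trimethylsilyl)hept-2-en-6-ynoate | C[Si](C)(C)C#C[C@H](O[Si](CC)(CC)CC)C/C(C)=C/C(=O)OCC | intermediate
7 | (2E,5R)-3-methyl-5-[(triethylsilyl)oxy]-7-(trimethylsilyl)hept-2-en-6-yn-1-ol | C[Si](C)(C)C#C[C@H](O[Si](CC)(CC)CC)C/C(C)=C/CO | intermediate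
8 | tert-butyl({(2E,5R)-3-methyl-5-[(triethylsilyl)oxy]-7-(trimethylsilyl)hept-2-en-6-yn-1-yl}oxy)diphenylsilane | C[Si](C)(C)C#C[C@H](O[Si](CC)(CC)CC)C/C(C)=C/CO[Si](c1ccccc1)(c1ccccc1)C(C)(C)C | intermediate
9 | {(3R,5E)-7-[(tert-butyldiphenylsilyl)oxy]-5-methyl-3-[(triethylsilyl)oxy]hept-5-en-1-yn-1-yl}lithium (lithium acetylide) | [Li]C#C[C@H](O[Si](CC)(CC)CC)C/C(C)=C/CO[Si](c1ccccc1)(c1ccccc1)C(C)(C)C | intermediate
10 | methyl (4R,6E)-8-[(tert-butyldiphenylsilyl)oxy]-6-methyl-4-[(triethylsilyl)oxy]oct-6-en-2-ynoate | COC(=O)C#C[C@H](O[Si](CC)(CC)CC)C/C(C)=C/CO[Si](c1ccccc1)(c1ccccc1)C(C)(C)C | intermediate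
11 | methyl (2E,4R,6E)-8-[(tert-butyldiphenylsilyl)oxy]-2-(diisobutylalumanyl)-6-methyl-4-[(triethylsilyl)oxy]octa-2,6-dienoate (vinylalane, Al cis to 3-H) | COC(=O)/C([Al](CC(C)C)CC(C)C)=C\[C@H](O[Si](CC)(CC)CC)C/C(C)=C/CO[Si](c1ccccc1)(c1ccccc1)C(C)(C)C | intermediate
12 | methyl (2Z,4R,6E)-8-[(tert-butyldiphenylsilyl)oxy]-6-methyl-2-[(4,4,5,5-tetramethyl-1,3,2-dioxaborolan-2-yl)methyl]-4-[(triethylsilyl)oxy]octa-2,6-dienoate (C4 cis to CO2Me) | COC(=O)/C(CB1OC(C)(C)C(C)(C)O1)=C\[C@H](O[Si](CC)(CC)CC)C/C(C)=C/CO[Si](c2ccccc2)(c3ccccc3)C(C)(C)C | intermediate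
13 | 2-methyl-2-vinyloxirane (racemic) | CC1(C=C)CO1 | starting material
14 | (2E)-4-chloro-2-methylbut-2-en-1-ol | OC/C(C)=C/CCl | intermediate
15 | (2E)-4-chloro-2-methylbut-2-en-1-yl acetate | CC(=O)OC/C(C)=C/CCl | intermediate
16 | (2E)-2-methyl-4-oxobut-2-en-1-yl acetate [(E)-4-acetoxy-3-methylbut-2-enal] | CC(=O)OC/C(C)=C/C=O | intermediate
17 | methyl (3S,4R,5E)-7-acetoxy-3-{(1R,3E)-5-[(tert-butyldiphenylsilyl)oxy]-3-methyl-1-[(triethylsilyl)oxy]pent-3-en-1-yl}-6-methyl-2-methylidene-4-[(4,4,5,5-tetramethyl-1,3,2-dioxaborolan-2-yl)oxy]hept-5-enoate (O-boryl hydroxy ester) | CC[Si](CC)(CC)O[C@H](C/C(C)=C/CO[Si](c2ccccc2)(c3ccccc3)C(C)(C)C)[C@@H](C(=C)C(=O)OC)[C@H](OB1OC(C)(C)C(C)(C)O1)/C=C(\C)COC(C)=O | intermediate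
18 | [(2E)-3-{(2R,3S)-3-[(1R,3E)-5-[(tert-butyldiphenylsilyl)oxy]-3-methyl-1-[(triethylsilyl)oxy]pent-3-en-1-yl]-4-methylidene-5-oxooxolan-2-yl}-2-methylprop-2-en-1-yl] acetate | CC[Si](CC)(CC)O[C@H](C/C(C)=C/CO[Si](c2ccccc2)(c3ccccc3)C(C)(C)C)[C@H]1C(=C)C(=O)O[C@@H]1/C=C(\C)COC(C)=O | intermediate
19 | [(2E)-3-{(2R,3R)-3-[(1R,3E)-5-[(tert-butyldiphenylsilyl)oxy]-1-hydroxy-3-methylpent-3-en-1-yl]-4-methylidene-5-oxooxolan-2-yl}-2-methylprop-2-en-1-yl] acetate | O[C@H](C/C(C)=C/CO[Si](c2ccccc2)(c3ccccc3)C(C)(C)C)[C@H]1C(=C)C(=O)O[C@@H]1/C=C(\C)COC(C)=O | intermediate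
20 | (1R,3E)-1-{(2R,3R)-2-[(1E)-3-acetoxy-2-methylprop-1-en-1-yl]-4-methylidene-5-oxooxolan-3-yl}-5-[(tert-butyldiphenylsilyl)oxy]-3-methylpent-3-en-1-yl 2-methylprop-2-enoate | C=C(C)C(=O)O[C@H](C/C(C)=C/CO[Si](c2ccccc2)(c3ccccc3)C(C)(C)C)[C@H]1C(=C)C(=O)O[C@@H]1/C=C(\C)COC(C)=O | intermediate
21 | (1R,3E)-1-{(2R,3R)-2-[(1E)-3-acetoxy-2-methylprop-1-en-1-yl]-4-methylidene-5-oxooxolan-3-yl}-5-hydroxy-3-methylpent-3-en-1-yl 2-methylprop-2-enoate | C=C(C)C(=O)O[C@H](C/C(C)=C/CO)[C@H]1C(=C)C(=O)O[C@@H]1/C=C(\C)COC(C)=O | target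

**Step count.** Total: 14 steps. Longest linear sequence: 11 steps (steps 1–7 and 11–14, from ethyl 3-methylbut-2-enoate).

**Steps most likely to fail**

1. Step 11 (key step). The facial selection at the boronate γ-carbon relative to the silyloxy stereocentre may be low or may run in the opposite sense (aldehyde approaching anti to the C–O bond rather than anti to the CH2 chain); the Lewis acid may also ionise the allylic borate. Fallback (inversion strategy, known chemistry): setting out from 3 and 4, the aldol of step 2 is run with the (S,S)-bisphosphoramide to give the (5S)-aldol ethyl (2E,5S)-5-hydroxy-3-methyl-7-(trimethylsilyl)hept-2-en-6-ynoate F1. The operations of steps 3–7 then give in turn the (5S)-triethylsilyl ether F2, the (5S)-allylic alcohol F3, the (5S)-tert-butyldiphenylsilyl ether F4, the (3S)-lithium acetylide F5, the (4S)-ynoate F6, the (4S)-vinylalane F7 and the (4S)-allylboronate F8. Union of F8 with 16 under the conditions of step 11, now with attack anti to the silyloxy group, should pass through the (1S)-O-boryl hydroxy ester F9 to the (2R,3S)-lactone with (1S)-silyloxy side chain F10. HF·pyridine then frees the (1S)-hydroxy lactone F11, and Mitsunobu esterification with methacrylic acid (PPh3, DIAD, THF, 0 °C) inverts this carbinol centre and comes back to the route at 20.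

2. Step 7. Competing 1,2-reduction of the ynoate, loss of alkene geometry through the aluminium allenolate and slow C-alkylation by the iodomethylboronate may erode yield and isomeric purity. Fallback (stepwise, known chemistry): setting out from 10, Pd(PPh3)4-catalysed syn hydrostannation with Bu3SnH (tin at C2) gives the α-stannyl enoate methyl (2E,4R,6E)-8-[(tert-butyldiphenylsilyl)oxy]-6-methyl-2-(tributylstannyl)-4-[(triethylsilyl)oxy]octa-2,6-dienoate F12. Iododestannylation with I2 (retention) gives the α-iodo enoate methyl (2E,4R,6E)-8-[(tert-butyldiphenylsilyl)oxy]-2-iodo-6-methyl-4-[(triethylsilyl)oxy]octa-2,6-dienoate F13. Negishi coupling of F13 with IZnCH2Bpin (Pd(PPh3)4, THF) comes back to the route at 12.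

3. Step 2. Enantiofacial control, γ- versus α-attack and E/Z control may be insufficient with the alkynyl aldehyde. Fallback (stereocentre set by ketone reduction instead of aldol): setting out from 3 and 4, a BF3·OEt2-promoted vinylogous Mukaiyama aldol gives the racemic aldol ethyl (2E)-5-hydroxy-3-methyl-7-(trimethylsilyl)hept-2-en-6-ynoate F14. NaHCO3-buffered Dess–Martin oxidation gives the ynone ethyl (2E)-3-methyl-5-oxo-7-(trimethylsilyl)hept-2-en-6-ynoate F15. Asymmetric transfer hydrogenation with RuCl[(R,R)-TsDPEN](p-cymene) in i-PrOH at rt, with the alkynyl group in the directing role, should give the (R)-propargylic alcohol and comes back to the route at 5.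

**Further compounds**

F1 | step 11 | ethyl (2E,5S)-5-hydroxy-3-methyl-7-(trimethylsilyl)hept-2-en-6-ynoate | C[Si](C)(C)C#C[C@@H](O)C/C(C)=C/C(=O)OCC
F2 | step 11 | ethyl (2E,5S)-3-methyl-5-[(triethylsilyl)oxy]-7-(trimethylsilyl)hept-2-en-6-ynoate | C[Si](C)(C)C#C[C@@H](O[Si](CC)(CC)CC)C/C(C)=C/C(=O)OCC
F3 | step 11 | (2E,5S)-3-methyl-5-[(triethylsilyl)oxy]-7-(trimethylsilyl)hept-2-en-6-yn-1-ol | C[Si](C)(C)C#C[C@@H](O[Si](CC)(CC)CC)C/C(C)=C/CO
F4 | step 11 | tert-butyl({(2E,5S)-3-methyl-5-[(triethylsilyl)oxy]-7-(trimethylsilyl)hept-2-en-6-yn-1-yl}oxy)diphenylsilane | C[Si](C)(C)C#C[C@@H](O[Si](CC)(CC)CC)C/C(C)=C/CO[Si](c1ccccc1)(c1ccccc1)C(C)(C)C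
F5 | step 11 | {(3S,5E)-7-[(tert-butyldiphenylsilyl)oxy]-5-methyl-3-[(triethylsilyl)oxy]hept-5-en-1-yn-1-yl}lithium | [Li]C#C[C@@H](O[Si](CC)(CC)CC)C/C(C)=C/CO[Si](c1ccccc1)(c1ccccc1)C(C)(C)C
F6 | step 11 | methyl (4S,6E)-8-[(tert-butyldiphenylsilyl)oxy]-6-methyl-4-[(triethylsilyl)oxy]oct-6-en-2-ynoate | COC(=O)C#C[C@@H](O[Si](CC)(CC)CC)C/C(C)=C/CO[Si](c1ccccc1)(c1ccccc1)C(C)(C)C
F7 | step 11 | methyl (2E,4S,6E)-8-[(tert-butyldiphenylsilyl)oxy]-2-(diisobutylalumanyl)-6-methyl-4-[(triethylsilyl)oxy]octa-2,6-dienoate | COC(=O)/C([Al](CC(C)C)CC(C)C)=C\[C@@H](O[Si](CC)(CC)CC)C/C(C)=C/CO[Si](c1ccccc1)(c1ccccc1)C(C)(C)C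
F8 | step 11 | methyl (2Z,4S,6E)-8-[(tert-butyldiphenylsilyl)oxy]-6-methyl-2-[(4,4,5,5-tetramethyl-1,3,2-dioxaborolan-2-yl)methyl]-4-[(triethylsilyl)oxy]octa-2,6-dienoate | COC(=O)/C(CB1OC(C)(C)C(C)(C)O1)=C\[C@@H](O[Si](CC)(CC)CC)C/C(C)=C/CO[Si](c2ccccc2)(c3ccccc3)C(C)(C)C
F9 | step 11 | methyl (3S,4R,5E)-7-acetoxy-3-{(1S,3E)-5-[(tert-butyldiphenylsilyl)oxy]-3-methyl-1-[(triethylsilyl)oxy]pent-3-en-1-yl}-6-methyl-2-methylidene-4-[(4,4,5,5-tetramethyl-1,3,2-dioxaborolan-2-yl)oxy]hept-5-enoate | CC[Si](CC)(CC)O[C@@H](C/C(C)=C/CO[Si](c2ccccc2)(c3ccccc3)C(C)(C)C)[C@@H](C(=C)C(=O)OC)[C@H](OB1OC(C)(C)C(C)(C)O1)/C=C(\C)COC(C)=O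
F10 | step 11 | [(2E)-3-{(2R,3S)-3-[(1S,3E)-5-[(tert-butyldiphenylsilyl)oxy]-3-methyl-1-[(triethylsilyl)oxy]pent-3-en-1-yl]-4-methylidene-5-oxooxolan-2-yl}-2-methylprop-2-en-1-yl] acetate | CC[Si](CC)(CC)O[C@@H](C/C(C)=C/CO[Si](c2ccccc2)(c3ccccc3)C(C)(C)C)[C@H]1C(=C)C(=O)O[C@@H]1/C=C(\C)COC(C)=O
F11 | step 11 | [(2E)-3-{(2R,3R)-3-[(1S,3E)-5-[(tert-butyldiphenylsilyl)oxy]-1-hydroxy-3-methylpent-3-en-1-yl]-4-methylidene-5-oxooxolan-2-yl}-2-methylprop-2-en-1-yl] acetate | O[C@@H](C/C(C)=C/CO[Si](c2ccccc2)(c3ccccc3)C(C)(C)C)[C@H]1C(=C)C(=O)O[C@@H]1/C=C(\C)COC(C)=O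
F12 | step 7 | methyl (2E,4R,6E)-8-[(tert-butyldiphenylsilyl)oxy]-6-methyl-2-(tributylstannyl)-4-[(triethylsilyl)oxy]octa-2,6-dienoate | COC(=O)/C([Sn](CCCC)(CCCC)CCCC)=C\[C@H](O[Si](CC)(CC)CC)C/C(C)=C/CO[Si](c1ccccc1)(c1ccccc1)C(C)(C)C
F13 | step 7 | methyl (2E,4R,6E)-8-[(tert-butyldiphenylsilyl)oxy]-2-iodo-6-methyl-4-[(triethylsilyl)oxy]octa-2,6-dienoate | COC(=O)/C(I)=C\[C@H](O[Si](CC)(CC)CC)C/C(C)=C/CO[Si](c1ccccc1)(c1ccccc1)C(C)(C)C
F14 | step 2 | ethyl (2E)-5-hydroxy-3-methyl-7-(trimethylsilyl)hept-2-en-6-ynoate (racemic) | C[Si](C)(C)C#CC(O)C/C(C)=C/C(=O)OCC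
F15 | step 2 | ethyl (2E)-3-methyl-5-oxo-7-(trimethylsilyl)hept-2-en-6-ynoate | C[Si](C)(C)C#CC(=O)C/C(C)=C/C(=O)OCC
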